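Longipinane numbering: enone bridge C11–C1(=O)–C2=C3(Me)–C4, cyclobutane C4–C5–C11–C10, chain C5–C6(Me2)–C7–C8–C9–C10. The plan exploits the fact that the four-carbon chain C6–C9 of the seven-membered ring spans the diagonal cyclobutane carbons C5 and C10. These are the ends of the central bond of a bicyclobutane whose wing tips C4 and C11 already carry the three-carbon bridge. A Lewis-acid-triggered, strain-releasing (4+3) annulation of this ester-activated tricyclo[4.1.0.0(2,7)]heptane with a 2-silyloxydiene forms C5–C6 and C9–C10 in one operation, closes the seven-membered ring and fixes C5 and C10. The ester on C10 is later reduced to the C10 methyl group.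

Key step: step 9

Assumption: the sense of induction of the two chiral catalysts (steps 4 and 17) is taken from simple cyclic enones; if the cage enone of step 17 responds in the opposite sense, the antipodal ligand is the one to use.

Terms: TBS = tert-butyldimethylsilyl. "Syn to C5" and "syn to C10" give the side of the C1–C2–C3 bridge on which a substituent stands. "Toward C4" and "toward C11" give the side of the C6–C9 chain.

Step 1
Reactants: 1 5-methylcyclohexane-1,3-dione
Product: 2 5-methyl-3-(2-methylpropoxy)cyclohex-2-en-1-one (racemic; 5R enantiomer drawn)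
Conditions: i-BuOH, p-TsOH·H2O (cat.), toluene, reflux, Dean–Stark
Reagents that add atoms: 2-methylpropan-1-ol, CC(C)CO
Why: Acid-catalysed condensation of a cyclic 1,3-dione with an alcohol under water removal is the standard entry to the vinylogous ester of a Stork–Danheiser sequence, and the product is racemic because either carbonyl group of achiral 1 can be etherified.

Step 2
Reactants: 2 5-methyl-3-(2-methylpropoxy)cyclohex-2-en-1-one; 3 methyl bromoacetate
Product: 4 methyl 2-[(1S,6R)-6-methyl-4-(2-methylpropoxy)-2-oxocyclohex-3-en-1-yl]acetate (racemic trans isomer; this enantiomer drawn)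
Conditions: LiN(i-Pr)2, THF, −78 °C; then 3, −78 to −30 °C
Reagents that add atoms: none
Why: In this Stork–Danheiser alkylation the amide base removes the α′ proton (future C4) kinetically and the cross-conjugated enolate is alkylated anti to the neighbouring methyl group, which sets the trans C3/C4 relationship.

Step 3
Reactants: 4 methyl 2-[(1S,6R)-6-methyl-4-(2-methylpropoxy)-2-oxocyclohex-3-en-1-yl]acetate
Product: 6 methyl 2-[(1S,6R)-6-methyl-4-oxocyclohex-2-en-1-yl]acetate (racemic trans isomer; this enantiomer drawn), via allylic alcohol 5 (not isolated)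
Conditions: NaBH4, CeCl3·7H2O, MeOH, 0 °C; then 1 M HCl, THF, rt
Reagents that add atoms: water, O
Why: Luche 1,2-reduction takes the vinylogous ester carbonyl but not the methyl ester, and acid then hydrolyses the enol ether with loss of water (Stork–Danheiser transposition), which places the C5=C11 double bond next to C4 without touching C3 or C4.

Step 4
Reactants: 6 methyl 2-[(1S,6R)-6-methyl-4-oxocyclohex-2-en-1-yl]acetate (racemate)
Product: 7 methyl 2-[(1S,4R,6R)-4-hydroxy-6-methylcyclohex-2-en-1-yl]acetate (single enantiomer; OH cis to the acetate arm; CH3 trans to it)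
Conditions: (S)-2-methyl-CBS-oxazaborolidine (20 mol %), catecholborane, toluene, −78 °C; chromatographic separation of the diastereomers
Reagents that add atoms: none
Why: The Corey–Bakshi–Shibata reduction serves as a divergent reaction on a racemic mixture, because the catalyst delivers hydride to the same carbonyl face of both enantiomers (alkenyl side as large group), so the wanted ketone gives the 1,4-cis alcohol 7 and its antipode gives the separable 1,4-trans alcohol, whereas a substrate-controlled Luche reduction would give the all-equatorial trans isomer, whose arm cannot sit pseudo-axial over the alkene in step 7.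

Step 5
Reactants: 7 methyl 2-[(1S,4R,6R)-4-hydroxy-6-methylcyclohex-2-en-1-yl]acetate
Product: 8 methyl 2-[(1S,4R,6R)-4-(tert-butyldimethylsilyloxy)-6-methylcyclohex-2-en-1-yl]acetate
Conditions: TBSCl, imidazole, DMF, rt
Reagents that add atoms: tert-butyldimethylsilyl chloride, CC(C)(C)[Si](C)(C)Cl
Why: Standard imidazole-promoted silylation proceeds with retention at C1 and gives an ether that tolerates the amide base, carbenoid, Lewis acid and hydride steps that follow.

Step 6
Reactants: 8 methyl 2-[(1S,4R,6R)-4-(tert-butyldimethylsilyloxy)-6-methylcyclohex-2-en-1-yl]acetate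
Product: 10 methyl 2-diazo-2-[(1S,4R,6R)-4-(tert-butyldimethylsilyloxy)-6-methylcyclohex-2-en-1-yl]acetate, via trifluoroacetyl ester 9 (not isolated)
Conditions: LiN(SiMe3)2, THF, −78 °C; CF3CO2CH2CF3; then 4-AcNHC6H4SO2N3, Et3N, H2O (1 equiv), MeCN, rt
Reagents that add atoms: 2,2,2-trifluoroethyl trifluoroacetate, FC(F)(F)COC(=O)C(F)(F)F (its CF3CO group stays only in 9); 4-acetamidobenzenesulfonyl azide, CC(=O)Nc1ccc(cc1)S(=O)(=O)N=[N+]=[N-] (N2 unit)
Why: In this deacylative Regitz diazo transfer the ester enolate is first C-trifluoroacetylated to activate C10 and the azide then transfers N2 with loss of the acyl group, which is the reliable way for simple alkyl esters and leaves C4 untouched.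

Step 7
Reactants: 10 methyl 2-diazo-2-[(1S,4R,6R)-4-(tert-butyldimethylsilyloxy)-6-methylcyclohex-2-en-1-yl]acetate
Product: 11 methyl (1R,2S,3R,5R,6R,7S)-5-(tert-butyldimethylsilyloxy)-3-methyltricyclo[4.1.0.0(2,7)]heptane-1-carboxylate (ester carbon C1 = C10; CH carbon C7 = C5; OTBS syn to C10; CH3 syn to C5)
Conditions: Rh2(O2CCPh3)4 (1 mol %), toluene, −78 °C, slow addition of 10
Reagents that add atoms: none
Why: This is the known rhodium-carbenoid intramolecular cyclopropanation of 2-diazopent-4-enoates to bicyclobutane-1-carboxylates, in which C10 can reach only the C5=C11 face on which its anchor at C4 stands (so C5, C10 and C11 follow from C4), and the bulky triphenylacetate ligands at low temperature are chosen instead of Rh2(OAc)4 because they hold back the 1,2-shift of the C4 hydrogen.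

Step 8
Reactants: 12 4-methylpent-1-en-3-one
Product: 13 3-(tert-butyldimethylsilyloxy)-4-methylpenta-1,3-diene
Conditions: TBSOTf, Et3N, CH2Cl2, 0 °C
Reagents that add atoms: tert-butyldimethylsilyl triflate, CC(C)(C)[Si](C)(C)OS(=O)(=O)C(F)(F)F
Why: Soft enolisation of a vinyl ketone whose only α-hydrogen is the isopropyl CH gives one regioisomer of the 2-silyloxydiene, and the robust silyl group is chosen so that the enol ether made in step 9 survives steps 10 and 11 as protection of the C7 ketone.

Step 9
Reactants: 11 methyl 5-(tert-butyldimethylsilyloxy)-3-methyltricyclo[4.1.0.0(2,7)]heptane-1-carboxylate; 13 3-(tert-butyldimethylsilyloxy)-4-methylpenta-1,3-diene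
Product: 15 tricyclic silyl enol ether (longipinane cage; C7(OTBS)=C8; C9H2; CO2Me on C10 in place of the methyl group; OTBS on C1 syn to C10; CH3 on C3 syn to C5), via ketene acetal enone 14 (not isolated)
Conditions: Sc(OTf)3 (10 mol %), 2,6-di-tert-butyl-4-methylpyridine (15 mol %), 4 Å MS, 13 (2 equiv), CH2Cl2, −40 to 0 °C
Reagents that add atoms: none
Why: Proposed new method: Sc(OTf)3 bound to the ester carbonyl draws electron density out of the strained C5–C10 bond so that C10 becomes enolate-like and C5 electrophilic; C6, the dimethyl-substituted α-carbon of 13, bonds to C5, the silyl group moves to the ester oxygen (14), and the ketene acetal carbon C10 then adds to the vinyl ketone terminus C9, which returns the silyl group to O7 as the C7=C8 enol ether. The closest known reaction type is the Lewis-acid-catalysed formal (4+3) annulation of aryl-substituted acyl bicyclobutanes with 2-silyloxydienes to bicyclo[4.1.1]octanes; new here are a secondary, aryl-free C5, a fully substituted nucleophilic carbon and a bicyclobutane bridged on its concave side. The one ring closed is the seven-membered ring C5–C6–C7–C8–C9–C10–C4(C11), formed by a 7-endo-trig (enol-exo) intramolecular Mukaiyama–Michael addition. C5 and C10 are controlled by the cage, since a four-atom tether can span the diagonal cyclobutane carbons only cis and only on the convex face anti to the C1–C2–C3 bridge, so their absolute configuration follows from C4 and C11 of 11. The rear lobe of C5, the usual entry of nucleophiles, points below the wing, where the C3 methyl group shields it and where an adduct could not cyclise, so C5–C6 bonding must occur with retention on the convex face through a late, ion-pair-like opening or an asynchronous, symmetry-allowed six-electron [σ2s+π4s] array. The step needs regioselectivity (C6 to C5, C9 to C10), secured by the single ester on C10 and the α-nucleophilicity of the diene, and 1,4- over 1,2-closure, favoured by the quaternary C6 next to the C7 carbonyl, while the hindered pyridine keeps triflic acid away from the silyl ethers.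

Step 10
Reactants: 15 tricyclic silyl enol ether with C10 ester
Product: 16 primary alcohol (as 15 but CH2OH on C10)
Conditions: LiAlH4, Et2O, 0 °C; aq. NaOH work-up
Reagents that add atoms: none
Why: Ester reduction with LiAlH4 leaves silyl ethers and silyl enol ethers untouched, so C7 stays masked while the hindered C10 ester goes to the neopentyl alcohol.

Step 11
Reactants: 16 primary alcohol
Product: 17 aldehyde (as 15 but CHO on C10)
Conditions: n-Pr4N[RuO4] (5 mol %), N-methylmorpholine N-oxide, 4 Å MS, CH2Cl2, rt
Reagents that add atoms: none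
Why: The neutral, anhydrous Ley–Griffith oxidation stops at the non-enolisable aldehyde and leaves both silyl groups in place.

Step 12
Reactants: 17 aldehyde
Product: 19 ketone (longipinane cage; C7=O; C8H2; C9H2; CH3 on C10; OTBS on C1 syn to C10; CH3 on C3 syn to C5), via N-silylhydrazone 18 (not isolated)
Conditions: TBSNHNHTBS, Sc(OTf)3 (1 mol %), CH2Cl2, rt, evaporate; then KOt-Bu, t-BuOH, DMSO, rt to 60 °C
Reagents that add atoms: 1,2-bis(tert-butyldimethylsilyl)hydrazine, CC(C)(C)[Si](C)(C)NN[Si](C)(C)C(C)(C)C (its N2 and silyl unit stay only in 18)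
Why: In the N-silylhydrazone variant of the Wolff–Kishner reduction the hydrazone forms without free hydrazine or water and loses N2 by an anionic pathway at low temperature, which avoids radical opening or cationic expansion of the cyclobutylcarbinyl system, while tert-butoxide also cleaves the enol silane to the C7 enolate, which is inert until work-up.

Step 13
Reactants: 19 ketone with C1 silyl ether
Product: 20 hydroxy ketone (as 19 but free OH on C1)
Conditions: n-Bu4NF, THF, rt
Reagents that add atoms: none
Why: Fluoride-mediated desilylation frees the secondary alcohol, and nothing else in 19 is sensitive because C6 is quaternary and no stereocentre is enolisable.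

Step 14
Reactants: 20 hydroxy ketone
Product: 21 diketone (C1=O and C7=O; CH3 on C3 syn to C5)
Conditions: n-Pr4N[RuO4] (5 mol %), N-methylmorpholine N-oxide, 4 Å MS, CH2Cl2, rt
Reagents that add atoms: none
Why: Ley–Griffith oxidation of the secondary alcohol removes the auxiliary C1 stereocentre, and the bridgehead C11 next to the new ketone cannot epimerise.

Step 15
Reactants: 21 diketone
Product: 23 2,8-dibromo diketone (Br on C2 syn to C5 and cis to the C3 methyl group; C8 epimers), via bis(silyl enol ether) 22 (not isolated)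
Conditions: TMSOTf (2.5 equiv), Et3N, CH2Cl2, 0 °C; then NBS (2.1 equiv), THF, −78 to 0 °C
Reagents that add atoms: trimethylsilyl triflate, C[Si](C)(C)OS(=O)(=O)C(F)(F)F (silyl groups only in 22); N-bromosuccinimide, O=C1CCC(=O)N1Br
Why: Soft enolisation followed by electrophilic bromination is regiochemically unambiguous because C1 can enolise only toward C2 (C11 is a bridgehead) and C7 only toward C8 (C6 is quaternary), and bromine enters C2 on the open face away from the C10 methyl group.

Step 16
Reactants: 23 2,8-dibromo diketone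
Product: 24 bis-enone (longipina-2,8-diene-1,7-dione; cage as in the target)
Conditions: Li2CO3, LiBr, DMF, 120 °C
Reagents that add atoms: none
Why: This double E2 dehydrobromination is stereoelectronically matched, since the axial C2 bromine is antiperiplanar to the C3 hydrogen, which lies under the C10 methyl group and would be out of reach for syn eliminations through palladium enolates or selenoxides, while C8–Br finds an anti hydrogen on C9 and the auxiliary C3 stereocentre disappears.

Step 17
Reactants: 24 bis-enone
Product: 26 (9R)-9-hydroxylongipin-2-ene-1,7-dione (OH on C9 toward C11), via C9 boronate 25 (not isolated)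
Conditions: CuCl (5 mol %), NaOt-Bu (7 mol %), (R)-1-[(Sp)-2-(diphenylphosphino)ferrocenyl]ethyldicyclohexylphosphine (6 mol %), B2pin2 (1.05 equiv), MeOH (2 equiv), THF, 0 °C to rt; then NaBO3·4H2O, THF–H2O, rt
Reagents that add atoms: bis(pinacolato)diboron, CC1(C)OB(OC1(C)C)B2OC(C)(C)C(C)(C)O2 (Bpin only in 25); sodium perborate, [Na+].[Na+].O[B-]1(O)OO[B-](O)(O)OO1 (oxygen on C9)
Why: In this copper-catalysed asymmetric conjugate borylation with stereoretentive perborate oxidation the copper boryl adds to the β-monosubstituted C8=C9 enone much faster than to the β,β-disubstituted, cage-shielded C2=C3 enone, and because the two faces of C9 differ only through remote groups the chiral diphosphine decides that boron, then oxygen, ends on the face toward C11.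

Step 18
Reactants: 26 (9R)-9-hydroxylongipin-2-ene-1,7-dione; 27 (E)-2-methylbut-2-enal
Product: 29 (7R,9R)-7-hydroxy-9-[(E)-2-methylbut-2-enoyloxy]longipin-2-en-1-one (OH on C7 toward C4), via C9 hemiacetal 28 (not isolated)
Conditions: SmI2 (30 mol %), 27 (5 equiv), THF, −10 °C
Reagents that add atoms: none
Why: In the Evans–Tishchenko reduction the samarium-bound C9 hemiacetal passes its hydride intramolecularly to the C7 carbonyl on the face of the C9 oxygen, which gives the 1,3-anti alcohol and leaves the tigloyl group on O9 only, so the two hydroxyl groups never have to be told apart and acyl migration across the ring-bound trans-1,3-diol is geometrically excluded.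

Step 19
Reactants: 29 (7R,9R)-7-hydroxy-9-[(E)-2-methylbut-2-enoyloxy]longipin-2-en-1-one
Product: 30 (4R,5S,7R,9R,10R,11R)-7-(3-methylbutanoyloxy)-9-[(E)-2-methylbut-2-enoyloxy]longipin-2-en-1-one (target CNP0194415.1)
Conditions: 3-methylbutanoyl chloride, pyridine, DMAP (cat.), CH2Cl2, 0 °C to rt
Reagents that add atoms: 3-methylbutanoyl chloride, CC(C)CC(=O)Cl
Why: DMAP-catalysed acylation of the remaining neopentyl-type secondary alcohol with an unhindered acid chloride proceeds with retention at C7 and completes the target.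

Compound list
1 | 5-methylcyclohexane-1,3-dione | CC1CC(=O)CC(=O)C1 | starting material
2 | 5-methyl-3-(2-methylpropoxy)cyclohex-2-en-1-one (racemic; 5R drawn) | CC(C)COC1=CC(=O)C[C@H](C)C1 | intermediate
3 | methyl bromoacetate | COC(=O)CBr | starting material
4 | methyl 2-[(1S,6R)-6-methyl-4-(2-methylpropoxy)-2-oxocyclohex-3-en-1-yl]acetate (racemic) | CC(C)COC1=CC(=O)[C@@H](CC(=O)OC)[C@H](C)C1 | intermediate
5 | methyl 2-[(1S,6R)-2-hydroxy-6-methyl-4-(2-methylpropoxy)cyclohex-3-en-1-yl]acetate (racemic; carbinol epimers) | CC(C)COC1=CC(O)[C@@H](CC(=O)OC)[C@H](C)C1 | intermediate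
6 | methyl 2-[(1S,6R)-6-methyl-4-oxocyclohex-2-en-1-yl]acetate (racemic) | O=C1C=C[C@@H](CC(=O)OC)[C@H](C)C1 | intermediate
7 | methyl 2-[(1S,4R,6R)-4-hydroxy-6-methylcyclohex-2-en-1-yl]acetate | O[C@H]1C=C[C@@H](CC(=O)OC)[C@H](C)C1 | intermediate
8 | methyl 2-[(1S,4R,6R)-4-(tert-butyldimethylsilyloxy)-6-methylcyclohex-2-en-1-yl]acetate | CC(C)(C)[Si](C)(C)O[C@H]1C=C[C@@H](CC(=O)OC)[C@H](C)C1 | intermediate
9 | methyl 2-[(1S,4R,6R)-4-(tert-butyldimethylsilyloxy)-6-methylcyclohex-2-en-1-yl]-4,4,4-trifluoro-3-oxobutanoate | CC(C)(C)[Si](C)(C)O[C@H]1C=C[C@@H](C(C(=O)OC)C(=O)C(F)(F)F)[C@H](C)C1 | intermediate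
10 | methyl 2-diazo-2-[(1S,4R,6R)-4-(tert-butyldimethylsilyloxy)-6-methylcyclohex-2-en-1-yl]acetate | CC(C)(C)[Si](C)(C)O[C@H]1C=C[C@@H](C(=[N+]=[N-])C(=O)OC)[C@H](C)C1 | intermediate
11 | methyl (1R,2S,3R,5R,6R,7S)-5-(tert-butyldimethylsilyloxy)-3-methyltricyclo[4.1.0.0(2,7)]heptane-1-carboxylate | COC(=O)[C@@]12[C@H]3[C@@H]1[C@H](C)C[C@@H](O[Si](C)(C)C(C)(C)C)[C@@H]23 | intermediate
12 | 4-methylpent-1-en-3-one | CC(C)C(=O)C=C | starting material
13 | 3-(tert-butyldimethylsilyloxy)-4-methylpenta-1,3-diene | CC(C)=C(O[Si](C)(C)C(C)(C)C)C=C | intermediate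
14 | ring-opened norpinane with 2-methyl-3-oxopent-4-en-2-yl on C5 (anti to the bridge) and C10=C(OMe)OTBS | C=CC(=O)C(C)(C)[C@@H]1[C@H]2[C@H](O[Si](C)(C)C(C)(C)C)C[C@@H](C)[C@@H]1C2=C(OC)O[Si](C)(C)C(C)(C)C | intermediate
15 | tricyclic silyl enol ether with C10 methyl ester | C1C=C(O[Si](C)(C)C(C)(C)C)C(C)(C)[C@@H]2[C@H]3[C@H](O[Si](C)(C)C(C)(C)C)C[C@@H](C)[C@@H]2[C@]31C(=O)OC | intermediate
16 | C10 hydroxymethyl compound | C1C=C(O[Si](C)(C)C(C)(C)C)C(C)(C)[C@@H]2[C@H]3[C@H](O[Si](C)(C)C(C)(C)C)C[C@@H](C)[C@@H]2[C@]31CO | intermediate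
17 | C10 aldehyde | C1C=C(O[Si](C)(C)C(C)(C)C)C(C)(C)[C@@H]2[C@H]3[C@H](O[Si](C)(C)C(C)(C)C)C[C@@H](C)[C@@H]2[C@]31C=O | intermediate
18 | N-TBS hydrazone of 17 | C1C=C(O[Si](C)(C)C(C)(C)C)C(C)(C)[C@@H]2[C@H]3[C@H](O[Si](C)(C)C(C)(C)C)C[C@@H](C)[C@@H]2[C@]31C=NN[Si](C)(C)C(C)(C)C | intermediate
19 | 1-(tert-butyldimethylsilyloxy)longipinan-7-one | C1CC(=O)C(C)(C)[C@@H]2[C@H]3[C@H](O[Si](C)(C)C(C)(C)C)C[C@@H](C)[C@@H]2[C@]31C | intermediate
20 | 1-hydroxylongipinan-7-one | C1CC(=O)C(C)(C)[C@@H]2[C@H]3[C@H](O)C[C@@H](C)[C@@H]2[C@]31C | intermediate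
21 | longipinane-1,7-dione | C1CC(=O)C(C)(C)[C@@H]2[C@H]3C(=O)C[C@@H](C)[C@@H]2[C@]31C | intermediate
22 | 1,7-bis(trimethylsilyloxy)longipina-1,7-diene | C1C=C(O[Si](C)(C)C)C(C)(C)[C@@H]2[C@H]3C(O[Si](C)(C)C)=C[C@@H](C)[C@@H]2[C@]31C | intermediate
23 | 2,8-dibromolongipinane-1,7-dione | C1C(Br)C(=O)C(C)(C)[C@@H]2[C@H]3C(=O)[C@@H](Br)[C@@H](C)[C@@H]2[C@]31C | intermediate
24 | longipina-2,8-diene-1,7-dione | C1=CC(=O)C(C)(C)[C@@H]2[C@H]3C(=O)C=C(C)[C@@H]2[C@]31C | intermediate
25 | 9-(pinacolatoboryl)longipin-2-ene-1,7-dione | CC1(C)OB(OC1(C)C)[C@@H]2CC(=O)C(C)(C)[C@@H]3[C@H]4C(=O)C=C(C)[C@@H]3[C@]42C | intermediate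
26 | (9R)-9-hydroxylongipin-2-ene-1,7-dione | O[C@@H]1CC(=O)C(C)(C)[C@@H]2[C@H]3C(=O)C=C(C)[C@@H]2[C@]31C | intermediate
27 | (E)-2-methylbut-2-enal | C/C=C(\C)C=O | starting material
28 | C9 hemiacetal of 26 with 27 (samarium-bound in the flask; drawn neutral) | C/C=C(\C)C(O)O[C@@H]1CC(=O)C(C)(C)[C@@H]2[C@H]3C(=O)C=C(C)[C@@H]2[C@]31C | intermediate
29 | (7R,9R)-7-hydroxy-9-[(E)-2-methylbut-2-enoyloxy]longipin-2-en-1-one | C/C=C(\C)C(=O)O[C@@H]1C[C@@H](O)C(C)(C)[C@@H]2[C@H]3C(=O)C=C(C)[C@@H]2[C@]31C | intermediate
30 | (4R,5S,7R,9R,10R,11R)-7-(3-methylbutanoyloxy)-9-[(E)-2-methylbut-2-enoyloxy]longipin-2-en-1-one | C/C=C(\C)C(=O)O[C@@H]1C[C@@H](OC(=O)CC(C)C)C(C)(C)[C@@H]2[C@H]3C(=O)C=C(C)[C@@H]2[C@]31C | target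

Total step count: 19. Longest linear sequence: 18 (steps 1–7 and 9–19; step 8 is a one-step side branch).

Steps most likely to fail

**Step 9.**
- What may go wrong: the hindered C6 terminus may fail to engage C5 on the convex face. It may instead enter along the rear lobe, which leads to an opening that cannot close. The aryl-free electrophilic centre may also rearrange by cyclopropylcarbinyl-type pathways, or the diene may be consumed by protodesilylation, before trapping occurs.
- Fallback: this uses known reactions only and makes the C5–C6 bond by carbonyl addition instead of bicyclobutane opening. It sets out from 11 and comes back at 15. Trifluoroacetic acid is added across the central bond (CH2Cl2, 0 °C) to give the C5 trifluoroacetate F1. K2CO3 in MeOH then frees the cyclobutanol F2, and n-Pr4N[RuO4] with N-methylmorpholine N-oxide oxidises it to the cyclobutanone F3, in which the C5 centre is erased. A TiCl4-mediated Mukaiyama aldol addition of 13 to this strained ketone, on the face anti to the C1–C3 bridge, gives the tertiary carbinol enone F4. KN(SiMe3)2 (2.2 equiv, THF, −78 °C) forms the alkoxide and the C10 ester enolate, which closes the seven-membered ring by intramolecular Michael addition to the hydroxy ketone F5. Methyl chlorooxoacetate with DMAP gives the tertiary oxalate F6. Bu3SnH with AIBN in toluene removes the oxygen, the cage leaving only one position for the incoming hydrogen, to give the keto ester F7. TBSOTf with Et3N converts F7 into 15.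

**Step 7.**
- What may go wrong: the 1,2-shift of the tertiary allylic C4 hydrogen to the carbenoid carbon, or carbenoid dimerisation, may outrun addition to the ring alkene.
- Fallback: two ionic 1,3-eliminations replace the carbene. The fallback sets out from 8 and comes back at 11. mCPBA (CH2Cl2, NaHCO3) epoxidises 8 on the face anti to the arm and the silyl ether to give the epoxide F8. LiN(SiMe3)2 forms the ester enolate, which opens the epoxide at C5 (3-exo-tet) to the norcaranol ester F9. MsCl with Et3N gives the mesylate F10. KN(SiMe3)2 then deprotonates C10 again, and the cyclopropyl ester enolate displaces the C11 mesylate with inversion to close 11.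

**Step 18.**
- What may go wrong: hemiacetal formation and hydride transfer may be slow with the conjugated aldehyde in the ring-bound system. Retro-aldol cleavage or consumption of the aldehyde by divalent samarium may then compete.
- Fallback: an external hydride and a separate acylation are used. The fallback sets out from 26 and comes back at 29. Me4N[BH(OAc)3] in MeCN–AcOH at −30 °C (hydroxyl-directed Saksena–Evans reduction, to which the C1 enone is inert) gives the anti diol F11. One equivalent of tiglic anhydride with DMAP then acylates preferentially the C9 hydroxyl group. Its quaternary neighbour C10 is tied back in the cyclobutane, whereas the C7 hydroxyl group is flanked by the CMe2 group. This gives 29, and wrongly acylated material is returned to F11 by methanolysis.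

Further compounds
F1 | step 9 | methyl 4-(tert-butyldimethylsilyloxy)-2-methyl-7-(trifluoroacetoxy)bicyclo[3.1.1]heptane-6-carboxylate | FC(F)(F)C(=O)OC1[C@H]2[C@H](O[Si](C)(C)C(C)(C)C)C[C@@H](C)[C@@H]1C2C(=O)OC
F2 | step 9 | methyl 4-(tert-butyldimethylsilyloxy)-7-hydroxy-2-methylbicyclo[3.1.1]heptane-6-carboxylate | OC1[C@H]2[C@H](O[Si](C)(C)C(C)(C)C)C[C@@H](C)[C@@H]1C2C(=O)OC
F3 | step 9 | methyl 4-(tert-butyldimethylsilyloxy)-2-methyl-7-oxobicyclo[3.1.1]heptane-6-carboxylate | O=C1[C@H]2[C@H](O[Si](C)(C)C(C)(C)C)C[C@@H](C)[C@@H]1C2C(=O)OC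
F4 | step 9 | methyl 4-(tert-butyldimethylsilyloxy)-7-hydroxy-2-methyl-7-(2-methyl-3-oxopent-4-en-2-yl)bicyclo[3.1.1]heptane-6-carboxylate | C=CC(=O)C(C)(C)[C@]1(O)[C@H]2[C@H](O[Si](C)(C)C(C)(C)C)C[C@@H](C)[C@@H]1C2C(=O)OC
F5 | step 9 | C5-hydroxy C7-keto cage ester (longipinane cage; OH on C5; CO2Me on C10; OTBS on C1) | C1CC(=O)C(C)(C)[C@]2(O)[C@H]3[C@H](O[Si](C)(C)C(C)(C)C)C[C@@H](C)[C@@H]2[C@]31C(=O)OC
F6 | step 9 | methyl oxalate of F5 at O5 | C1CC(=O)C(C)(C)[C@]2(OC(=O)C(=O)OC)[C@H]3[C@H](O[Si](C)(C)C(C)(C)C)C[C@@H](C)[C@@H]2[C@]31C(=O)OC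
F7 | step 9 | C7 ketone corresponding to 15 (CO2Me on C10; OTBS on C1) | C1CC(=O)C(C)(C)[C@@H]2[C@H]3[C@H](O[Si](C)(C)C(C)(C)C)C[C@@H](C)[C@@H]2[C@]31C(=O)OC
F8 | step 7 | epoxide of 8 (oxygen anti to the acetate arm and to OTBS) | CC(C)(C)[Si](C)(C)O[C@H]1[C@@H]2O[C@@H]2[C@@H](CC(=O)OC)[C@H](C)C1
F9 | step 7 | methyl 3-(tert-butyldimethylsilyloxy)-2-hydroxy-5-methylbicyclo[4.1.0]heptane-7-carboxylate | CC(C)(C)[Si](C)(C)O[C@H]1[C@H](O)[C@H]2C(C(=O)OC)[C@H]2[C@H](C)C1
F10 | step 7 | mesylate of F9 | CC(C)(C)[Si](C)(C)O[C@H]1[C@H](OS(C)(=O)=O)[C@H]2C(C(=O)OC)[C@H]2[C@H](C)C1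
F11 | step 18 | (7R,9R)-7,9-dihydroxylongipin-2-en-1-one | O[C@@H]1C[C@@H](O)C(C)(C)[C@@H]2[C@H]3C(=O)C=C(C)[C@@H]2[C@]31C
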